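**Retrosynthetic overview**
1. Target ⇒ (C3 propionylation, Luche reduction, C8 acetylation, opening of a temporary C8–O–C12 lactone) a 3-oxo α-methylene cis-lactone; its C7–C11 bond ⇒ tethered 1,6-addition/methylenation on an 8β-hydroxy-4,6-dien-3-one, which comes from bromohydrin formation/elimination on the ring-B alkene.
2. Ring B ⇒ ring-closing metathesis (C7=C8) of two allyl groups: C5–C6 from a Stork–Danheiser allylation, C10–C9 from a Pd-catalysed decarboxylative allylation that sets C10.
3. Ring A ⇒ one-pot Michael (C1–C10)/Claisen (C3–C4) union of allyl 2-methyl-3-oxopentanoate (C15–C4–C5 and C10–C14) with allyl acrylate (C1–C3); the allyl ester on C10 is first the activating group and later the source of C9 and C8.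
4. Enabling feature: in ring A the oxygen on C3 and the sp2 carbon C5 are 1,3-related across C4, and the quaternary C10 is α to C5. Ring A is therefore a masked 2-methylcyclohexane-1,3-dione whose C5 carbonyl has C10 and C4 as its two α-carbons.
5. Ring order: ring A (step 2), then ring B (step 6); the lactone ring made in step 9 is temporary and is opened in step 10.

Key step: step 2

Remark: eudesmane numbering is used (ring A = C1–C5 and C10, ring B = C5–C10, C11–C13 = acrylate carbons, C14 on C10, C15 on C4; β = the face of C14); the target is read as (3S,7R,8R,10R), that is with the C3 and C8 oxygens, the C7 side chain and C14 all β. Compounds 2–6 are racemic.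

Step 1
Reactants: 1 allyl propionate (two molecules)
Product: 2 allyl 2-methyl-3-oxopentanoate
Conditions: TiCl4, Bu3N, TMSOTf (cat.), CH2Cl2, 0 °C
Reagents that add atoms: none
Why: A titanium-mediated Claisen self-condensation (Ti-Claisen) should convert the simple ester cleanly into the 2-methyl-3-oxo ester, whose new stereocentre is enolizable and of no consequence.

Step 2
Reactants: 2 allyl 2-methyl-3-oxopentanoate; 3 allyl acrylate
Product: 5 allyl 1,3-dimethyl-2,4-dioxocyclohexane-1-carboxylate, via diallyl 2-methyl-2-propanoylpentanedioate 4 (not isolated)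
Conditions: t-BuOK (0.1 equiv), THF, 0 °C, slow addition of 3; then t-BuOK (1.2 equiv), 0 °C → rt; aq. HCl
Reagents that add atoms: none
Why: Catalytic t-BuOK generates the doubly stabilized C10 carbanion of β-keto ester 2, which adds to the β-carbon (C1) of allyl acrylate (Michael addition) to give the quaternary keto diester 4; a full equivalent of base then forms the ethyl-ketone enolate at C4, which attacks the side-chain ester carbonyl C3 (intramolecular Claisen, that is Dieckmann-type, acylation) and expels allyloxide, and deprotonation of the acidic C4–H of the resulting 2-methyl-1,3-dione drives the sequence to completion. The closest known reaction type is the tandem Michael–Claisen synthesis of cyclohexane-1,3-diones (dimedone synthesis, 5-oxoalkanoate to cyclohexane-1,3-dione). Ring A closes in the second event by a 6-(enolendo)-exo-trig acyl substitution. C10 and C4 are formed without control and need none: C4 is enolized and later sp2, and the racemic C10 centre is erased and set again by the catalyst in step 4, where its allyl ester is ionized. The step needs Michael addition at C10 and not at C4 (only C10–H is acidic enough under catalytic base), ring closure from C4 onto C3 and not onto the ester at C10 (that would give a four-membered ring), and no ester scrambling (both esters are allyl esters, so exchange with the expelled allyloxide is degenerate).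

Step 3
Reactants: 5 allyl 1,3-dimethyl-2,4-dioxocyclohexane-1-carboxylate
Product: 6 allyl 4-methoxy-1,3-dimethyl-2-oxocyclohex-3-ene-1-carboxylate
Conditions: HC(OMe)3, MeOH, TsOH·H2O (cat.), rt
Reagents that add atoms: trimethyl orthoformate, COC(OC)OC
Why: Acid-catalysed enol etherification of the 1,3-dione with an orthoformate should take place at the C3 carbonyl, which is remote from the quaternary C10 and therefore less hindered, so that the C5 ketone stays part of the β-keto ester needed in step 4.

Step 4
Reactants: 6 allyl 4-methoxy-1,3-dimethyl-2-oxocyclohex-3-ene-1-carboxylate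
Product: 7 (R)-6-allyl-3-methoxy-2,6-dimethylcyclohex-2-en-1-one
Conditions: Pd2(dba)3 (2.5 mol %), (R)-t-BuPHOX (6 mol %), toluene, 30 °C
Reagents that add atoms: none
Why: Palladium-catalysed decarboxylative asymmetric allylic alkylation (enantioselective Tsuji allylation) of an α-quaternary allyl β-keto ester: zerovalent palladium ionizes the allyl ester, CO2 is lost and the resulting prochiral enolate recombines with the allyl group under control of the PHOX ligand, so both enantiomers of 6 converge and C10 is set as (R), the (R)-ligand being chosen by analogy with the known (S)-ligand to (S)-2-allyl-2-methylcyclohexanone correlation.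

Step 5
Reactants: 7 (R)-6-allyl-3-methoxy-2,6-dimethylcyclohex-2-en-1-one; 8 allylmagnesium bromide
Product: 10 (4R)-3,4-diallyl-2,4-dimethylcyclohex-2-en-1-one, via the tertiary alkoxide adduct 9 (not isolated)
Conditions: 8 (1.5 equiv), THF, 0 °C; then 1 M aq. HCl, rt
Reagents that add atoms: water, O
Why: Stork–Danheiser enone transposition: 1,2-addition of the allyl Grignard reagent to the vinylogous ester carbonyl (C5) and acid hydrolysis of the resulting tertiary allylic alcohol and enol ether place the ketone at C3, the double bond at C4=C5 and the new C5–C6 bond, without touching C10.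

Step 6
Reactants: 10 (4R)-3,4-diallyl-2,4-dimethylcyclohex-2-en-1-one
Product: 11 (4aR)-1,4a-dimethyl-4,4a,5,8-tetrahydronaphthalen-2(3H)-one
Conditions: second-generation Grubbs catalyst RuCl2(=CHPh)(PCy3)(H2IMes) (3 mol %), CH2Cl2 (0.01 M), 40 °C
Reagents that add atoms: none
Why: Ring-closing metathesis of the two monosubstituted allyl groups closes ring B as a cyclohexene (C7=C8) with loss of ethene, the tetrasubstituted enone double bond being inert to the catalyst.

Step 7
Reactants: 11 (4aR)-1,4a-dimethyl-4,4a,5,8-tetrahydronaphthalen-2(3H)-one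
Product: 13 (4aR,6R)-6-hydroxy-1,4a-dimethyl-4,4a,5,6-tetrahydronaphthalen-2(3H)-one, via the 7α-bromo-8β-hydroxy bromohydrin 12 (not isolated)
Conditions: NBS, THF/H2O (3:1), 0 °C, dark; then DBU (2.5 equiv), rt
Reagents that add atoms: water, O; N-bromosuccinimide, O=C1CCC(=O)N1Br (its bromine is carried only by 12)
Why: Bromohydrin formation followed by vinylogous E1cB elimination: the bromonium ion should form on the α face of the isolated C7=C8 bond (anti to the axial C14 methyl) and be opened trans-diaxially by water at C8 (Fürst–Plattner rule, as in the 2β-hydroxy-3α-bromo adducts of Δ2-steroids), which sets the 8β-oxygen, and DBU then removes the acidic γ-proton at C6 of the enone and expels the axial bromide at C7 (directly or through the 7β,8β-epoxide) to give the linear dienone without touching C8.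

Step 8
Reactants: 13 (4aR,6R)-6-hydroxy-1,4a-dimethyl-4,4a,5,6-tetrahydronaphthalen-2(3H)-one; 14 2-(diethoxyphosphoryl)acetic acid
Product: 15 (2R,8aR)-5,8a-dimethyl-6-oxo-1,2,6,7,8,8a-hexahydronaphthalen-2-yl 2-(diethoxyphosphoryl)acetate
Conditions: DCC, DMAP (cat.), CH2Cl2, 0 °C → rt
Reagents that add atoms: none
Why: Steglich esterification attaches the future C11–C12 unit to the 8β-oxygen with retention at C8.

Step 9
Reactants: 15 (2R,8aR)-5,8a-dimethyl-6-oxo-1,2,6,7,8,8a-hexahydronaphthalen-2-yl 2-(diethoxyphosphoryl)acetate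
Product: 17 (3aR,8aR,9aR)-5,8a-dimethyl-3-methylidene-3a,4,7,8,8a,9-hexahydronaphtho[2,3-b]furan-2,6(3H,9aH)-dione, via the α-phosphono cis-lactone 16 (not isolated)
Conditions: K2CO3, 18-crown-6 (cat.), THF, rt; then 37% aq. CH2O, rt
Reagents that add atoms: formaldehyde, C=O
Why: Tethered intramolecular conjugate (1,6-) addition followed by Horner–Wadsworth–Emmons methylenation with formaldehyde, the known route to α-methylene γ-lactones: the phosphonate-stabilized carbanion held on the 8β-oxygen can reach the δ-carbon C7 of the dienone only from the β face (5-exo-trig closure, as in the known cyclizations of O-malonyl and O-acetoacetyl 4-hydroxycyclohexadienones to cis-fused γ-lactones), so the cis fusion (C7–C11 bond β, H-7 α) is dictated by the tether, the dienolate reprotonates to the conjugated Δ4-3-ketone and the α-phosphono lactone then olefinates formaldehyde to create C11=C13.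

Step 10
Reactants: 17 (3aR,8aR,9aR)-5,8a-dimethyl-3-methylidene-3a,4,7,8,8a,9-hexahydronaphtho[2,3-b]furan-2,6(3H,9aH)-dione
Product: 19 methyl 2-[(2R,3R,4aR)-3-hydroxy-4a,8-dimethyl-7-oxo-1,2,3,4,4a,5,6,7-octahydronaphthalen-2-yl]prop-2-enoate, via the potassium carboxylate 18 (not isolated)
Conditions: KOH (1.05 equiv), THF/H2O, 0 °C; evaporate; MeI, DMF, 0 °C → rt
Reagents that add atoms: potassium hydroxide, [K+].[OH-]; iodomethane, CI
Why: Saponification of the γ-lactone followed by O-alkylation of the carboxylate salt with iodomethane gives the seco methyl ester without an acidic stage in which the γ-hydroxy acid could relactonize, hydroxide being expected to attack the lactone carbonyl faster than the exocyclic methylene, and C7 and C8 are not touched.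

Step 11
Reactants: 19 methyl 2-[(2R,3R,4aR)-3-hydroxy-4a,8-dimethyl-7-oxo-1,2,3,4,4a,5,6,7-octahydronaphthalen-2-yl]prop-2-enoate
Product: 20 methyl 2-[(2R,3R,4aR)-3-acetoxy-4a,8-dimethyl-7-oxo-1,2,3,4,4a,5,6,7-octahydronaphthalen-2-yl]prop-2-enoate
Conditions: Ac2O, DMAP, pyridine, CH2Cl2, rt
Reagents that add atoms: acetic anhydride, CC(=O)OC(C)=O
Why: DMAP-catalysed acetylation of the axial 8β-alcohol, carried out at once on crude 19 so that acylation outruns relactonization, fixes the open form.

Step 12
Reactants: 20 methyl 2-[(2R,3R,4aR)-3-acetoxy-4a,8-dimethyl-7-oxo-1,2,3,4,4a,5,6,7-octahydronaphthalen-2-yl]prop-2-enoate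
Product: 21 methyl 2-[(2R,3R,4aR,7S)-3-acetoxy-7-hydroxy-4a,8-dimethyl-1,2,3,4,4a,5,6,7-octahydronaphthalen-2-yl]prop-2-enoate
Conditions: NaBH4, CeCl3·7H2O, MeOH, −78 °C
Reagents that add atoms: none
Why: Luche reduction is 1,2-selective, so the acrylate and the acetate survive, and hydride should add to the C3 carbonyl of the 4-methyl-Δ4-3-ketone from the α face, anti to the axial C14 methyl as in Δ4-3-keto steroids, to give the pseudo-equatorial 3β-alcohol (3S).

Step 13
Reactants: 21 methyl 2-[(2R,3R,4aR,7S)-3-acetoxy-7-hydroxy-4a,8-dimethyl-1,2,3,4,4a,5,6,7-octahydronaphthalen-2-yl]prop-2-enoate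
Product: 22 methyl 2-[(2R,3R,4aR,7S)-3-acetoxy-4a,8-dimethyl-7-(propanoyloxy)-1,2,3,4,4a,5,6,7-octahydronaphthalen-2-yl]prop-2-enoate (CNP0198123.1)
Conditions: (EtCO)2O, DMAP (cat.), Et3N, CH2Cl2, 0 °C → rt
Reagents that add atoms: propionic anhydride, CCC(=O)OC(=O)CC
Why: DMAP-catalysed acylation of the only free hydroxyl with propionic anhydride gives the 3β-propionate with retention and completes the target.

**Compound list**
1 | allyl propionate | CCC(=O)OCC=C | starting material
2 | allyl 2-methyl-3-oxopentanoate (racemic) | CCC(=O)C(C)C(=O)OCC=C | intermediate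
3 | allyl acrylate | C=CC(=O)OCC=C | starting material
4 | diallyl 2-methyl-2-propanoylpentanedioate (racemic) | CCC(=O)C(C)(CCC(=O)OCC=C)C(=O)OCC=C | intermediate
5 | allyl 1,3-dimethyl-2,4-dioxocyclohexane-1-carboxylate (racemic, C3 epimers and enol forms) | CC1C(=O)CCC(C)(C(=O)OCC=C)C1=O | intermediate
6 | allyl 4-methoxy-1,3-dimethyl-2-oxocyclohex-3-ene-1-carboxylate (racemic) | COC1=C(C)C(=O)C(C)(C(=O)OCC=C)CC1 | intermediate
7 | (R)-6-allyl-3-methoxy-2,6-dimethylcyclohex-2-en-1-one | COC1=C(C)C(=O)[C@@](C)(CC=C)CC1 | intermediate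
8 | allylmagnesium bromide | C=CC[Mg]Br | starting material
9 | (6R)-1,6-diallyl-3-methoxy-2,6-dimethylcyclohex-2-en-1-ol (present as its bromomagnesium alkoxide, both C1 epimers) | C=CCC1(O)C(C)=C(OC)CC[C@]1(C)CC=C | intermediate
10 | (4R)-3,4-diallyl-2,4-dimethylcyclohex-2-en-1-one | C=CCC1=C(C)C(=O)CC[C@]1(C)CC=C | intermediate
11 | (4aR)-1,4a-dimethyl-4,4a,5,8-tetrahydronaphthalen-2(3H)-one | CC1=C2CC=CC[C@@]2(C)CCC1=O | intermediate
12 | (4aR,6R,7R)-7-bromo-6-hydroxy-1,4a-dimethyl-4,4a,5,6,7,8-hexahydronaphthalen-2(3H)-one (7α-Br, 8β-OH) | CC1=C2C[C@@H](Br)[C@H](O)C[C@@]2(C)CCC1=O | intermediate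
13 | (4aR,6R)-6-hydroxy-1,4a-dimethyl-4,4a,5,6-tetrahydronaphthalen-2(3H)-one (8β-hydroxy-4,6-dien-3-one) | CC1=C2C=C[C@H](O)C[C@@]2(C)CCC1=O | intermediate
14 | 2-(diethoxyphosphoryl)acetic acid | CCOP(=O)(CC(=O)O)OCC | starting material
15 | (2R,8aR)-5,8a-dimethyl-6-oxo-1,2,6,7,8,8a-hexahydronaphthalen-2-yl 2-(diethoxyphosphoryl)acetate | CC1=C2C=C[C@H](OC(=O)CP(=O)(OCC)OCC)C[C@@]2(C)CCC1=O | intermediate
16 | cis-fused α-(diethoxyphosphoryl) γ-lactone (C11 epimers; 17 with H and P(O)(OEt)2 on C11 in place of the methylidene) | CCOP(=O)(OCC)C1C(=O)O[C@@H]2C[C@@]3(C)CCC(=O)C(C)=C3C[C@H]12 | intermediate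
17 | (3aR,8aR,9aR)-5,8a-dimethyl-3-methylidene-3a,4,7,8,8a,9-hexahydronaphtho[2,3-b]furan-2,6(3H,9aH)-dione (3-oxoeudesma-4,11(13)-dien-12,8β-olide) | C=C1C(=O)O[C@@H]2C[C@@]3(C)CCC(=O)C(C)=C3C[C@H]12 | intermediate
18 | potassium 2-[(2R,3R,4aR)-3-hydroxy-4a,8-dimethyl-7-oxo-1,2,3,4,4a,5,6,7-octahydronaphthalen-2-yl]prop-2-enoate | C=C(C(=O)[O-])[C@H]1CC2=C(C)C(=O)CC[C@]2(C)C[C@H]1O.[K+] | intermediate
19 | methyl 2-[(2R,3R,4aR)-3-hydroxy-4a,8-dimethyl-7-oxo-1,2,3,4,4a,5,6,7-octahydronaphthalen-2-yl]prop-2-enoate | C=C(C(=O)OC)[C@H]1CC2=C(C)C(=O)CC[C@]2(C)C[C@H]1O | intermediate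
20 | methyl 2-[(2R,3R,4aR)-3-acetoxy-4a,8-dimethyl-7-oxo-1,2,3,4,4a,5,6,7-octahydronaphthalen-2-yl]prop-2-enoate | C=C(C(=O)OC)[C@H]1CC2=C(C)C(=O)CC[C@]2(C)C[C@H]1OC(C)=O | intermediate
21 | methyl 2-[(2R,3R,4aR,7S)-3-acetoxy-7-hydroxy-4a,8-dimethyl-1,2,3,4,4a,5,6,7-octahydronaphthalen-2-yl]prop-2-enoate | C=C(C(=O)OC)[C@H]1CC2=C(C)[C@@H](O)CC[C@]2(C)C[C@H]1OC(C)=O | intermediate
22 | methyl 2-[(2R,3R,4aR,7S)-3-acetoxy-4a,8-dimethyl-7-(propanoyloxy)-1,2,3,4,4a,5,6,7-octahydronaphthalen-2-yl]prop-2-enoate (CNP0198123.1) | C=C(C(=O)OC)[C@H]1CC2=C(C)[C@@H](OC(=O)CC)CC[C@]2(C)C[C@H]1OC(C)=O | target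

**Step count and risks**
Total step count: 13. Longest linear sequence: 13 steps (from allyl propionate 1).

The three steps most likely to fail:

Step 7. What may go wrong: water may open the bromonium ion at C7 or from the wrong face, or bromination may occur at the bis-allylic C6 position, so that the 8β configuration is not secured. Fallback: starting from 11, epoxidation with mCPBA (NaHCO3, CH2Cl2), which should occur on the α face anti to C14, gives the 7α,8α-epoxide F1. DBU opens it by the same vinylogous E1cB process to the 8α-hydroxy dienone F2. Mitsunobu esterification of F2 with acid 14 (PPh3, DIAD, toluene) inverts C8 and gives 15, where the route is rejoined.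

Step 9. What may go wrong: closure of the five-membered ring by the ester-tethered carbanion may be slow (unfavourable ester conformation, enolendo geometry), so that intermolecular addition or olefination of formaldehyde before ring closure takes over. Fallback: starting from 13, esterification with mono-allyl malonate (DCC, DMAP) gives the mixed malonate F3. Cs2CO3 in MeCN effects the malonate Michael closure to the α-(allyloxycarbonyl) cis-lactone F4. Pd(PPh3)4 with morpholine removes the allyl group to give the lactone acid F5. Decarboxylative Mannich methylenation (aq. CH2O, Et2NH, then NaOAc/AcOH) gives 17, where the route is rejoined.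

Step 10. What may go wrong: relactonization of the γ-hydroxy ester during alkylation or work-up. Fallback: starting from 17, after the same KOH opening to 18, both oxygens are silylated (TBSOTf, 2,6-lutidine) to the silyl ester silyl ether F6. The silyl ester alone is hydrolysed (K2CO3, aq. MeOH) to the acid F7, which can no longer lactonize. TMSCHN2 gives the methyl ester F8, and Cu(OTf)2-catalysed Ac2O exchanges the silyl ether for the acetate to give 20, where the route is rejoined.

**Further compounds**
F1 | step 7 | (4aR,6S,7R)-6,7-epoxy-1,4a-dimethyl-4,4a,5,6,7,8-hexahydronaphthalen-2(3H)-one (7α,8α-epoxide) | CC1=C2C[C@H]3O[C@H]3C[C@@]2(C)CCC1=O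
F2 | step 7 | (4aR,6S)-6-hydroxy-1,4a-dimethyl-4,4a,5,6-tetrahydronaphthalen-2(3H)-one (8α-epimer of 13) | CC1=C2C=C[C@@H](O)C[C@@]2(C)CCC1=O
F3 | step 9 | allyl (2R,8aR)-5,8a-dimethyl-6-oxo-1,2,6,7,8,8a-hexahydronaphthalen-2-yl malonate | CC1=C2C=C[C@H](OC(=O)CC(=O)OCC=C)C[C@@]2(C)CCC1=O
F4 | step 9 | cis-fused α-(allyloxycarbonyl) γ-lactone (C11 epimers; 17 with H and CO2allyl on C11 in place of the methylidene) | C=CCOC(=O)C1C(=O)O[C@@H]2C[C@@]3(C)CCC(=O)C(C)=C3C[C@H]12
F5 | step 9 | cis-fused α-carboxy γ-lactone (C11 epimers; 17 with H and CO2H on C11 in place of the methylidene) | OC(=O)C1C(=O)O[C@@H]2C[C@@]3(C)CCC(=O)C(C)=C3C[C@H]12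
F6 | step 10 | tert-butyldimethylsilyl 2-[(2R,3R,4aR)-3-(tert-butyldimethylsilyloxy)-4a,8-dimethyl-7-oxo-1,2,3,4,4a,5,6,7-octahydronaphthalen-2-yl]prop-2-enoate | C=C(C(=O)O[Si](C)(C)C(C)(C)C)[C@H]1CC2=C(C)C(=O)CC[C@]2(C)C[C@H]1O[Si](C)(C)C(C)(C)C
F7 | step 10 | 2-[(2R,3R,4aR)-3-(tert-butyldimethylsilyloxy)-4a,8-dimethyl-7-oxo-1,2,3,4,4a,5,6,7-octahydronaphthalen-2-yl]prop-2-enoic acid | C=C(C(=O)O)[C@H]1CC2=C(C)C(=O)CC[C@]2(C)C[C@H]1O[Si](C)(C)C(C)(C)C
F8 | step 10 | methyl 2-[(2R,3R,4aR)-3-(tert-butyldimethylsilyloxy)-4a,8-dimethyl-7-oxo-1,2,3,4,4a,5,6,7-octahydronaphthalen-2-yl]prop-2-enoate | C=C(C(=O)OC)[C@H]1CC2=C(C)C(=O)CC[C@]2(C)C[C@H]1O[Si](C)(C)C(C)(C)C
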